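**Assumption:** the target is taken exactly as drawn, (4S) with both trisubstituted alkenes E; methyl 3,5-dibromo-4-methoxybenzoate and prenylmagnesium chloride (THF solution) are taken as catalogue compounds.

## Retrosynthetic overview

1. Target 16 ⇐ hydroxy-enal 13 by enal 1,2-reduction and ester hydrolysis in one pot.
2. 13 ⇐ bis-enal 7 + tertiary boronate 11: the C4′–C5′ bond and the only stereocentre (4S) come from a chiral-phosphoric-acid-catalysed linear prenylation of one of two homotopic aldehydes (proposed new step).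
3. 7 ⇐ diallyl arene 4 + methacrolein (two-directional cross-metathesis, sets both E-alkenes); 4 ⇐ dibromide 1 + allyl-Bpin (double Suzuki coupling).
4. 11 ⇐ prenylmagnesium chloride + iPrO-Bpin (SE2′ borylation).
5. No ring is formed; the benzene ring is bought in 1.

## Route

**Step 1**
Reactants: 1 methyl 3,5-dibromo-4-methoxybenzoate; 2 2-allyl-4,4,5,5-tetramethyl-1,3,2-dioxaborolane
Product: 4 methyl 3,5-diallyl-4-methoxybenzoate, via mono-allyl bromide 3 (not isolated)
Conditions: 2 (3 equiv), Pd(PPh3)4 (10 mol%), CsF (6 equiv), THF, reflux, 24 h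
Reagents that add atoms: allylboronic acid pinacol ester 2, C=CCB1OC(C)(C)C(C)(C)O1
Why: Suzuki–Miyaura allyl–aryl coupling, in which zerovalent palladium inserts into each electron-poor C–Br bond, fluoride-activated allyl-Bpin transmetallates and reductive elimination gives the allylarene, while anhydrous CsF avoids ester hydrolysis and limits allyl-to-propenyl isomerisation.

**Step 2**
Reactants: 4 methyl 3,5-diallyl-4-methoxybenzoate; 5 methacrolein
Product: 7 methyl 4-methoxy-3,5-bis[(E)-3-methyl-4-oxobut-2-en-1-yl]benzoate, via mono-enal 6 (not isolated)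
Conditions: 5 (12 equiv), second-generation Hoveyda–Grubbs catalyst (H2IMes)Cl2Ru(=CH-C6H4-2-OiPr) (2 × 4 mol%), 1,4-benzoquinone (10 mol%), CH2Cl2, 40 °C, 24 h
Reagents that add atoms: methacrolein 5, CC(=C)C=O
Why: Two-directional olefin cross-metathesis of terminal alkenes with an excess of a 1,1-disubstituted enal gives the trisubstituted enals as the E isomers (CHO trans to ArCH2) under thermodynamic control, and benzoquinone suppresses Ru–H-mediated migration of the allyl double bonds.

**Step 3**
Reactants: 8 (3-methylbut-2-en-1-yl)magnesium chloride; 9 2-isopropoxy-4,4,5,5-tetramethyl-1,3,2-dioxaborolane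
Product: 11 2-(2-methylbut-3-en-2-yl)-4,4,5,5-tetramethyl-1,3,2-dioxaborolane, via magnesium borate complex 10 (not isolated)
Conditions: 8 (1.05 equiv), THF, −78 °C → rt; HCl·Et2O (1.0 equiv), 0 °C; filtration, distillation below 50 °C under reduced pressure
Reagents that add atoms: prenylmagnesium chloride 8, CC(C)=CC[Mg]Cl
Why: Allylic Grignard borylation, in which the Grignard reagent attacks the B–O electrophile through a six-membered SE2′ transition state at its more substituted terminus, and direct trapping as the pinacol ester (no 1,3-borotropic shift at these temperatures) preserves the tertiary reverse-prenyl boronate.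

**Step 4**
Reactants: 7 methyl 4-methoxy-3,5-bis[(E)-3-methyl-4-oxobut-2-en-1-yl]benzoate; 11 2-(2-methylbut-3-en-2-yl)-4,4,5,5-tetramethyl-1,3,2-dioxaborolane
Product: 13 methyl 3-[(2E,4S)-4-hydroxy-3,7-dimethylocta-2,6-dien-1-yl]-4-methoxy-5-[(E)-3-methyl-4-oxobut-2-en-1-yl]benzoate, via O-Bpin borate 12 (not isolated)
Conditions: 11 (0.7 equiv), (S)-TRIP [(S)-3,3′-bis(2,4,6-triisopropylphenyl)-1,1′-binaphthyl-2,2′-diyl hydrogen phosphate] (5 mol%), 4 Å MS, toluene, −30 → 0 °C, 36 h; aq. NaHCO3; chromatography, recovered 7 recycled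
Reagents that add atoms: α,α-dimethylallyl-Bpin 11, C=CC(C)(C)B1OC(C)(C)C(C)(C)O1
Why: Proposed new method: chiral-phosphoric-acid-catalysed allylboration with a tertiary α,α-dimethylallyl pinacolboronate, in which the P–OH hydrogen-bonds the pseudo-axial pinacol oxygen and P=O binds the formyl C–H, so that in a closed chair (Zimmerman–Traxler) transition state the unsubstituted CH2= terminus of 11 attacks the Si face of one of the two homotopic aldehydes of 7 with allylic transposition, giving the linear prenyl group and the (4S) carbinol (no E/Z issue because the boron-bearing carbon carries two identical methyls); the closest known reaction type is the chiral-phosphoric-acid-catalysed allylboration of aldehydes with allyl-Bpin and α-monosubstituted allyl-Bpin reagents, from which the (S)-catalyst to (S)-alcohol sense is extrapolated, and 0.7 equiv of 11 should give about 45% mono-adduct, about 12% bis-adduct and about 42% recyclable 7.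

**Step 5**
Reactants: 13 methyl 3-[(2E,4S)-4-hydroxy-3,7-dimethylocta-2,6-dien-1-yl]-4-methoxy-5-[(E)-3-methyl-4-oxobut-2-en-1-yl]benzoate
Product: 16 3-[(2E,4S)-4-hydroxy-3,7-dimethylocta-2,6-dien-1-yl]-5-[(E)-4-hydroxy-3-methylbut-2-en-1-yl]-4-methoxybenzoic acid, via ester diol 14 (not isolated), via lithium carboxylate 15 (not isolated)
Conditions: NaBH4 (1.0 equiv), MeOH–THF, 0 °C, 30 min; then LiOH·H2O (6 equiv), H2O, 40 °C, 8 h; 1 M HCl to pH 4, 0 °C
Reagents that add atoms: lithium hydroxide, [Li+].[OH-] (supplies the carboxyl OH oxygen)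
Why: Chemoselective 1,2-reduction of the enal by borohydride (ester and alkenes untouched) followed in the same flask by BAc2 saponification of the unhindered methyl benzoate, with the (4S) carbinol not involved and acidification only to pH 4 to avoid allylic ionisation.

## Compound list

1 | methyl 3,5-dibromo-4-methoxybenzoate | COC(=O)c1cc(Br)c(OC)c(Br)c1 | starting material
2 | 2-allyl-4,4,5,5-tetramethyl-1,3,2-dioxaborolane (allyl-Bpin) | C=CCB1OC(C)(C)C(C)(C)O1 | starting material
3 | methyl 3-allyl-5-bromo-4-methoxybenzoate | COC(=O)c1cc(Br)c(OC)c(CC=C)c1 | intermediate (not isolated)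
4 | methyl 3,5-diallyl-4-methoxybenzoate | COC(=O)c1cc(CC=C)c(OC)c(CC=C)c1 | intermediate
5 | methacrolein (2-methylprop-2-enal) | CC(=C)C=O | starting material
6 | methyl 3-allyl-4-methoxy-5-[(E)-3-methyl-4-oxobut-2-en-1-yl]benzoate | COC(=O)c1cc(CC=C)c(OC)c(C/C=C(\C)C=O)c1 | intermediate (not isolated)
7 | methyl 4-methoxy-3,5-bis[(E)-3-methyl-4-oxobut-2-en-1-yl]benzoate | COC(=O)c1cc(C/C=C(\C)C=O)c(OC)c(C/C=C(\C)C=O)c1 | intermediate
8 | (3-methylbut-2-en-1-yl)magnesium chloride (prenylmagnesium chloride) | CC(C)=CC[Mg]Cl | starting material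
9 | 2-isopropoxy-4,4,5,5-tetramethyl-1,3,2-dioxaborolane (iPrO-Bpin) | CC(C)OB1OC(C)(C)C(C)(C)O1 | starting material
10 | chloromagnesium 2-isopropoxy-4,4,5,5-tetramethyl-2-(2-methylbut-3-en-2-yl)-1,3,2-dioxaborolan-2-uide | C=CC(C)(C)[B-]1(OC(C)C)OC(C)(C)C(C)(C)O1.[Mg+]Cl | intermediate (not isolated)
11 | 2-(2-methylbut-3-en-2-yl)-4,4,5,5-tetramethyl-1,3,2-dioxaborolane (α,α-dimethylallyl-Bpin) | C=CC(C)(C)B1OC(C)(C)C(C)(C)O1 | intermediate
12 | methyl 3-[(2E,4S)-3,7-dimethyl-4-[(4,4,5,5-tetramethyl-1,3,2-dioxaborolan-2-yl)oxy]octa-2,6-dien-1-yl]-4-methoxy-5-[(E)-3-methyl-4-oxobut-2-en-1-yl]benzoate | COC(=O)c1cc(C/C=C(\C)C=O)c(OC)c(C/C=C(\C)[C@@H](OB2OC(C)(C)C(C)(C)O2)CC=C(C)C)c1 | intermediate (not isolated)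
13 | methyl 3-[(2E,4S)-4-hydroxy-3,7-dimethylocta-2,6-dien-1-yl]-4-methoxy-5-[(E)-3-methyl-4-oxobut-2-en-1-yl]benzoate | COC(=O)c1cc(C/C=C(\C)C=O)c(OC)c(C/C=C(\C)[C@@H](O)CC=C(C)C)c1 | intermediate
14 | methyl 3-[(2E,4S)-4-hydroxy-3,7-dimethylocta-2,6-dien-1-yl]-5-[(E)-4-hydroxy-3-methylbut-2-en-1-yl]-4-methoxybenzoate | COC(=O)c1cc(C/C=C(\C)CO)c(OC)c(C/C=C(\C)[C@@H](O)CC=C(C)C)c1 | intermediate (not isolated)
15 | lithium 3-[(2E,4S)-4-hydroxy-3,7-dimethylocta-2,6-dien-1-yl]-5-[(E)-4-hydroxy-3-methylbut-2-en-1-yl]-4-methoxybenzoate | [Li+].[O-]C(=O)c1cc(C/C=C(\C)CO)c(OC)c(C/C=C(\C)[C@@H](O)CC=C(C)C)c1 | intermediate (not isolated)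
16 | 3-[(2E,4S)-4-hydroxy-3,7-dimethylocta-2,6-dien-1-yl]-5-[(E)-4-hydroxy-3-methylbut-2-en-1-yl]-4-methoxybenzoic acid | COc1c(C/C=C(\C)CO)cc(C(=O)O)cc1C/C=C(\C)[C@@H](O)CC=C(C)C | target

## Step count and risks

Total step count: 5 (steps 1, 2, 4 and 5 on the main line; step 3 makes the prenylating reagent).
Longest linear sequence: 4 steps (1 → 4 → 7 → 13 → 16).

Three steps most likely to fail:

**Step 4 (proposed new step).** The tertiary boronate may react too slowly inside the catalyst pocket or give low ee. The ee and absolute configuration of 13 are checked by chiral HPLC and Mosher ester analysis on the first run; if the (R) alcohol is found, (R)-TRIP is used instead. The statistical mono-addition also limits the yield per pass. The fallback uses known chemistry, sets out from 7 and comes back at 13, one step longer. Bis-enal 7 is treated with allyl-Bpin 2 (0.7 equiv) and (S)-TRIP (5 mol%) in toluene at −30 °C, the established chiral-phosphoric-acid-catalysed allylboration. This gives the pinacol borate methyl 4-methoxy-3-[(2E,4S)-3-methyl-4-[(4,4,5,5-tetramethyl-1,3,2-dioxaborolan-2-yl)oxy]hepta-2,6-dien-1-yl]-5-[(E)-3-methyl-4-oxobut-2-en-1-yl]benzoate F1, hydrolysed on work-up to the (S)-homoallylic alcohol methyl 3-[(2E,4S)-4-hydroxy-3-methylhepta-2,6-dien-1-yl]-4-methoxy-5-[(E)-3-methyl-4-oxobut-2-en-1-yl]benzoate F2. Cross-metathesis of its terminal vinyl group with 2-methyl-2-butene (used as co-solvent in CH2Cl2, second-generation Grubbs catalyst (H2IMes)(PCy3)Cl2Ru=CHPh, rt) then turns the allyl group into the prenyl group and delivers 13. The trisubstituted alkenes and the enal do not take part.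

**Step 2 (double cross-metathesis with methacrolein).** Risks are incomplete second metathesis, migration of the allyl double bonds and methacrolein oligomerisation. The fallback sets out from 4 and comes back at 7. Ozonolysis of both allyl groups (O3, CH2Cl2, −78 °C; Me2S) gives the dialdehyde methyl 4-methoxy-3,5-bis(2-oxoethyl)benzoate F3. This is used crude in a double Wittig olefination with the stabilised ylide 2-(triphenylphosphoranylidene)propanal (2.5 equiv, toluene, 80 °C), which builds both E-configured 2-methyl enals and gives 7.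

**Step 3 (SE2′ borylation).** The linear prenyl boronate may form in part, or the tertiary boronate may isomerise on distillation. The linear isomer would give the reverse-prenyl alcohol in step 4, so the reagent must be regio-pure by 1H NMR. The fallback sets out from 9 and comes back at 11 by a Matteson-type 1,2-metallate route. Boronate 9 is treated with isopropylmagnesium chloride (THF, −78 °C) to give the ate complex chloromagnesium 2-isopropoxy-2-isopropyl-4,4,5,5-tetramethyl-1,3,2-dioxaborolan-2-uide F4. Quenching with HCl·Et2O collapses it to 2-isopropyl-4,4,5,5-tetramethyl-1,3,2-dioxaborolane F5. Radical bromination α to boron (Br2, hν, cyclohexane, 0 °C) gives 2-(2-bromopropan-2-yl)-4,4,5,5-tetramethyl-1,3,2-dioxaborolane F6. Vinylmagnesium bromide (THF, −78 °C) forms the vinyl ate complex bromomagnesium 2-(2-bromopropan-2-yl)-4,4,5,5-tetramethyl-2-vinyl-1,3,2-dioxaborolan-2-uide F7. On warming with ZnCl2 the vinyl group undergoes a 1,2-shift that displaces bromide and gives 11 with the C–B bond fixed at the tertiary carbon.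

## Further compounds

F1 | step 4 | methyl 4-methoxy-3-[(2E,4S)-3-methyl-4-[(4,4,5,5-tetramethyl-1,3,2-dioxaborolan-2-yl)oxy]hepta-2,6-dien-1-yl]-5-[(E)-3-methyl-4-oxobut-2-en-1-yl]benzoate | COC(=O)c1cc(C/C=C(\C)C=O)c(OC)c(C/C=C(\C)[C@@H](OB2OC(C)(C)C(C)(C)O2)CC=C)c1
F2 | step 4 | methyl 3-[(2E,4S)-4-hydroxy-3-methylhepta-2,6-dien-1-yl]-4-methoxy-5-[(E)-3-methyl-4-oxobut-2-en-1-yl]benzoate | COC(=O)c1cc(C/C=C(\C)C=O)c(OC)c(C/C=C(\C)[C@@H](O)CC=C)c1
F3 | step 2 | methyl 4-methoxy-3,5-bis(2-oxoethyl)benzoate | COC(=O)c1cc(CC=O)c(OC)c(CC=O)c1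
F4 | step 3 | chloromagnesium 2-isopropoxy-2-isopropyl-4,4,5,5-tetramethyl-1,3,2-dioxaborolan-2-uide | CC(C)O[B-]1(C(C)C)OC(C)(C)C(C)(C)O1.[Mg+]Cl
F5 | step 3 | 2-isopropyl-4,4,5,5-tetramethyl-1,3,2-dioxaborolane | CC(C)B1OC(C)(C)C(C)(C)O1
F6 | step 3 | 2-(2-bromopropan-2-yl)-4,4,5,5-tetramethyl-1,3,2-dioxaborolane | CC(C)(Br)B1OC(C)(C)C(C)(C)O1
F7 | step 3 | bromomagnesium 2-(2-bromopropan-2-yl)-4,4,5,5-tetramethyl-2-vinyl-1,3,2-dioxaborolan-2-uide | C=C[B-]1(C(C)(C)Br)OC(C)(C)C(C)(C)O1.[Mg+]Br
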